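1.80 is the number to look at: that much E stands against each X charged in this flask.

| flask | X | E | remark | time |
|---|---|---|---|---|
| zeta | 34 mM (in portions, 4) | 61.2 mM | the very flask that is asked about, followed so far; portions every 2.5 s |  |
| flask | 34 mM (in portions, 4) | 61.2 mM | the portions of X follow each other after 2.5 s, the first at the start | 3.0 min |

zeta run (percent of the X charged)

| time / s | X / % | J / % |
|---|---|---|
| 10.0 | 94.0 | 0 |
| 15.0 | 89.8 | 0.3 |
| 25.0 | 83.2 | 0 |
| 30.0 | 80.2 | 0.2 |

(scatter of a reading: 0.5 percentage points)

- conversion of X at 3.0 min
- amount of J at 3.0 min, in percent of the X charged
- amount of J if the flask were left three thousand times as long, in percent of the X charged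

- percent here means X units held: one G counts as two
- what is said of J includes G
- what may be going on: X + E -> D + Z; Z + E -> D + L; L + E -> D + J; X + J <-> G
- what has gone from X into another species counts as reacted, even if it can come back
- in an amount of J, one G counts as one J

The bench rule says that with E in excess you treat c_E as constant, so X decays pseudo-first-order with a half-life that stretches as c_E shrinks. Over the readings so far, X falls from 94.0 % at 10.0 s to 80.2 % at 30.0 s. That gives you the E clock, the half-life of X at the charged c_E, as a reading of 1.46 min. At a different c_E, multiply it by the charged c_E over the new one.

Run it to 3.0 min at constant c_E and conversion comes to 76.0 %. Now find the border. Each X lost takes at least one E, so with a ratio of 1.80 that conversion costs 42.2 % of the E, and c_E is plainly not constant. Slow the clock by using the mean of the start and end c_E, and you get 67.6 %. That is your figure.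

The forecast is slightly lower: conversion 66 %, "a bit more if G forms", with J at 6 % and 35 % after the long wait.

The flask gives conversion 73.0 %, J 11.5 % and, after the long wait, J 45.8 %.

    X + E → D + Z (k = 0.147 /M/s)
    Z + E → D + L (k = 0.0957 /M/s)
    L + E → D + J (k = 0.325 /M/s)
    X + J ⇌ G, settled at all times (K = 450 /M)

The conversion beats your clock. By 3.00 min, E stands at 46 % of its charge, and that shrinking supply, together with reading the flask at that time and not ten times later, is part of what holds the conversion at 73.0 %: the simulated run without the shrinking reads 88.0 %, and the run left ten times as long reads 96.1 %.

Now take the neighbour flask with 24 mM of E, a ratio of 0.706. Its clock starts at 3.71 min, and constant c_E gives 42.9 %, while the mean c_E gives 32.3 %. The computed conversion there is 35.2 %.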